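**Retrosynthetic overview**
1. Structural feature: C4 of ring A carries C15 and lies between the two oxygen-bearing carbons C3 and C5. Removing this one carbon leaves a five-membered ring (C10, C1, C2, C3, C5) in which C3 and C5 are bonded directly and can form the two ends of an enol ether.
2. 26 ⇒ Δ4 3α-angelate 25 (the Schenck ene reaction puts OOH on C5 and moves the alkene to C4=C15) ⇒ 3β-alcohol 23 (Mitsunobu) ⇒ enone 22 (Luche).
3. 22 ⇒ hydrindane silyl enol ether 18 + chloro(methyl)carbene from diazirine 20. This forms C3–C4 and C4–C5, so ring A is made last, by one-carbon expansion.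
4. 18 ⇒ ring B is functionalised (C7 arm from an allyl group, 8β-OAc) while C5 is held trigonal as a t-BuMe2Si enol ether, so that axial C14 steers C7 and C8. The arm stays below the ester oxidation level until O-8 is acetylated, which prevents closure to the 8,12-lactone.
5. Hydrindane ⇒ Diels–Alder reaction of 1 (five-membered ring, purchased) with 2 (ring B), with resolution at 7. Ring order: five-membered ring, ring B, ring A.

Key step: step 14

Remark on numbering: eudesmane locants are used throughout. In the hydrindanes, ring B is C5–C10 and the five-membered ring is C10, C1, C2, C3, C5. C14 is the methyl on C10 (β), and C4 and C15 are absent until step 14. Compounds 3, 4, 6 and 7 are racemic and are drawn as the enantiomer that is carried on.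
Assumption: the enantiomer collected in step 4 is identified by anomalous-dispersion X-ray analysis of a crystalline later compound such as acid 16. The configuration at C5 in 11–17 does not matter, because step 12 removes it.

Step 1
Reactants: 1 3-methylcyclopent-2-en-1-one; 2 2-(trimethylsilyloxy)buta-1,3-diene
Product: 3 rac-cis-10-methyl-8-(trimethylsilyloxy)hydrind-7-en-3-one (H-5 and C14 both β)
Conditions: AlBr3/AlMe3 (5:1, 0.3 equiv), 2 (2 equiv), PhMe/CH2Cl2, −5 °C; Et3N, then cold aq NaHCO3
Reagents that add atoms: none
Why: Lewis-acid-accelerated Diels–Alder reaction of a hindered β,β-disubstituted enone, in which the CH2 terminus next to the silyloxy carbon of 2 bonds to the β-carbon of 1 (para orientation, so the oxygen ends on C8), AlMe3 removes protic acid so that the enol ether survives, and suprafacial addition sets H-5 cis to C14 while creating the quaternary C10 in racemic form.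

Step 2
Reactants: 3 rac-Diels–Alder adduct
Product: 4 rac-3-(tert-butyldimethylsilyloxy)-10β-methyl-8-(trimethylsilyloxy)hydrinda-3(5),7-diene
Conditions: t-BuMe2SiOTf, Et3N, CH2Cl2, 0 °C → rt
Reagents that add atoms: tert-butyldimethylsilyl triflate, CC(C)(C)[Si](C)(C)OS(=O)(=O)C(F)(F)F
Why: Soft enolisation of a 2-alkylcyclopentanone with a silyl triflate and a tertiary amine should give the more substituted C3=C5 enol ether and leave the Me3Si enol ether untouched because no nucleophile for silicon is present; this masks the C3 ketone and makes C5 trigonal, which forces ring B into the chair with axial C14, whereas the flexible cis-hydrindanone would favour the wrong 7α epimer.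

Step 3
Reactants: 4 rac-bis(enol ether); 5 allyl bromide
Product: 7 rac-7β-allyl-3-(tert-butyldimethylsilyloxy)-10β-methylhydrind-3(5)-en-8-one, via lithium Δ7-enolate 6 (not isolated)
Conditions: MeLi, THF, 0 °C; 5, DMPU, −78 → −20 °C; crude product: DBU (cat.), PhMe, rt
Reagents that add atoms: methyllithium, [Li]C (supplies the lithium of 6, nothing in 7)
Why: MeLi attacks only the Me3Si group (t-BuMe2Si enol ethers are inert to it) and so releases the Δ7 lithium enolate regiospecifically, SN2 enolate alkylation forms C7–C11, and base equilibration of the epimerisable C7 should place the allyl group equatorial, that is β and cis to C14; an allyl group is used rather than an acetate ester because an ester arm would lactonise onto O-8 in step 5.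

Step 4
Reactants: 7 rac-allyl ketone
Product: 8 (7S,10R)-7β-allyl-3-(tert-butyldimethylsilyloxy)-10β-methylhydrind-3(5)-en-8-one
Conditions: preparative HPLC, amylose tris(3,5-dimethylphenylcarbamate) phase, hexane/i-PrOH
Reagents that add atoms: none
Why: Resolution by chromatography on a polysaccharide chiral stationary phase under neutral normal-phase conditions that a t-BuMe2Si enol ether tolerates; no stereocentre is made or changed, and 7 is the first intermediate robust enough for the separation.

Step 5
Reactants: 8 allyl ketone
Product: 9 7β-allyl-3-(tert-butyldimethylsilyloxy)-10β-methylhydrind-3(5)-en-8β-ol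
Conditions: LiBH(s-Bu)3 (L-Selectride), THF, −78 → −20 °C; NaOH, H2O2, 0 °C
Reagents that add atoms: none
Why: Reduction of a cyclohexanone with a bulky trialkylborohydride, in which the axial (β) trajectory at C8 is blocked by the syn-axial C14 methyl, so hydride should arrive equatorially from the α side and give the axial 8β-alcohol cis to the 7β-allyl group.

Step 6
Reactants: 9 8β-alcohol
Product: 10 8β-acetoxy-7β-allyl-3-(tert-butyldimethylsilyloxy)-10β-methylhydrind-3(5)-ene
Conditions: Ac2O, DMAP, Et3N, CH2Cl2, rt
Reagents that add atoms: acetic anhydride, CC(=O)OC(C)=O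
Why: DMAP-catalysed acylation of a hindered axial alcohol with retention at C8 under basic conditions that leave the silyl enol ether intact.

Step 7
Reactants: 10 acetate
Product: 11 8β-acetoxy-7β-allyl-10β-methyl-5βH-hydrindan-3-one
Conditions: Bu4NF, AcOH, THF, 0 °C
Reagents that add atoms: none
Why: Buffered fluoride cleavage of the silyl enol ether, which has now done its work as mask and conformational lock; protonation at C5 should give the more stable cis-hydrindanone, and the buffer protects the acetate.

Step 8
Reactants: 11 keto acetate
Product: 13 (8β-acetoxy-10β-methyl-3-oxo-5βH-hydrindan-7β-yl)acetaldehyde, via ozonide 12 (not isolated)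
Conditions: O3, CH2Cl2, −78 °C; Me2S, −78 °C → rt
Reagents that add atoms: ozone, [O-][O+]=O
Why: Ozonolysis (Criegee mechanism) of the only alkene in the molecule followed by reductive work-up leaves C11 and C12 as the acetaldehyde arm without touching any stereocentre.

Step 9
Reactants: 13 aldehyde
Product: 15 8β-acetoxy-3-oxo-4,15-dinor-5βH-eudesm-11(13)-en-12-al, via Mannich base 14 (not isolated)
Conditions: CH2=NMe2+ I− (Eschenmoser's salt), Et3N, CH2Cl2, rt
Reagents that add atoms: Eschenmoser's salt, C=[N+](C)C.[I-]
Why: Mannich reaction of the aldehyde enol with the iminium salt and β-elimination of dimethylamine introduces C13 as the methylene group; under these amine-base conditions only the aldehyde enolises, not the ketone or the acetate.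

Step 10
Reactants: 15 enal
Product: 16 8β-acetoxy-3-oxo-4,15-dinor-5βH-eudesm-11(13)-en-12-oic acid
Conditions: NaClO2, NaH2PO4, 2-methylbut-2-ene, t-BuOH/H2O, 0 °C → rt
Reagents that add atoms: sodium chlorite, [Na+].[O-]Cl=O
Why: Pinnick oxidation converts an α-substituted acrolein to the acrylic acid without attacking the alkene, the ketone or the acetate, the hypochlorite formed being trapped by the sacrificial alkene.

Step 11
Reactants: 16 acid
Product: 17 methyl 8β-acetoxy-3-oxo-4,15-dinor-5βH-eudesm-11(13)-en-12-oate
Conditions: MeI, K2CO3, DMF, 0 °C → rt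
Reagents that add atoms: iodomethane, CI
Why: SN2 O-alkylation of the carboxylate under a base too weak to enolise the ketone for C-alkylation or to cleave the acetate.

Step 12
Reactants: 17 keto ester
Product: 18 methyl 8β-acetoxy-3-(trimethylsilyloxy)-4,15-dinoreudesma-3(5),11(13)-dien-12-oate
Conditions: Me3SiI, (Me3Si)2NH, CH2Cl2, −20 °C → rt; pentane, cold aq NaHCO3; used crude
Reagents that add atoms: iodotrimethylsilane, C[Si](C)(C)I
Why: Thermodynamic enol silylation, in which reversible O-silylation and deprotonation should funnel the 2-alkylcyclopentanone to the tetrasubstituted C3=C5 enol ether, the two esters being much weaker Lewis bases than the ketone and any iodide adduct of the acrylate reverting on basic work-up.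

Step 13
Reactants: 19 acetamidine hydrochloride
Product: 20 3-chloro-3-methyl-3H-diazirine
Conditions: aq NaOCl, LiCl, DMSO, 0–25 °C; swept with N2 into pentane at −78 °C, kept as a cold dilute solution behind a shield
Reagents that add atoms: sodium hypochlorite, [Na+].[O-]Cl
Why: Graham oxidation, in which double N-chlorination of the amidine, base-induced N–N closure and capture of chloride at carbon give the 3-chloro-3-alkyldiazirine.

Step 14
Reactants: 18 silyl enol ether; 20 3-chloro-3-methyl-3H-diazirine
Product: 22 methyl 8β-acetoxy-3-oxoeudesma-4,11(13)-dien-12-oate, via chlorocyclopropane adduct 21 (not isolated)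
Conditions: 20 (about 8 equiv, cold pentane solution, in portions), 18 at about 1 M in pentane, hv 365 nm, −10 °C; then Et3N, PhMe, 90 °C
Reagents that add atoms: none
Why: Proposed new method: photolysis of 20 expels N2 and gives singlet chloro(methyl)carbene, which should add in a concerted (2+1) cheletropic step to the electron-rich C3=C5 bond of 18 from the α face (anti to C14) to give 21, whose chloride over the five-membered ring ionises in concert with disrotatory opening of the C3–C5 bond (Woodward–Hoffmann–DePuy rule) to a silyloxyallyl cation that loses Me3SiCl and gives 22. The closest known reactions are the ring expansion of cycloalkanone silyl enol ethers to 2-methylcycloalk-2-enones with the carbenoid from MeCHCl2 and n-BuLi, which the esters here would not survive, and the photochemical cyclopropanation of simple alkenes with 20; their combination on a tetrasubstituted, ester-bearing enol ether is what is new. The three-membered ring C3–C4–C5 closes by cycloaddition, and ring A then arises by electrocyclic expansion that merges the three- and five-membered rings, not by an end-to-end cyclisation. No new stereocentre survives, because C3, C4 and C5 of 21 all become trigonal in 22, and C7, C8 and C10 are not touched. The step needs chemoselectivity for the enol ether over the 1,1-disubstituted acrylate, which the electrophilic carbene and the donor oxygen secure, it needs the insertion site to be fixed, which the position of the enol ether double bond does, and it must outrun the 1,2-hydrogen shift of the carbene to vinyl chloride, which a high substrate concentration and excess 20 address. Only the C4 epimer of 21 with chloride over the five-membered ring can open, so adduct with chloride on the side of OSiMe3 and C6 is lost material.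

Step 15
Reactants: 22 enone
Product: 23 methyl 8β-acetoxy-3β-hydroxyeudesma-4,11(13)-dien-12-oate
Conditions: NaBH4, CeCl3·7H2O, MeOH, −78 → −20 °C
Reagents that add atoms: none
Why: Luche reduction gives clean 1,2-addition to the enone and leaves the acrylate and acetate alone, and axial delivery of hydride to C3 from the α face, away from the axial C14 methyl, should give the pseudoequatorial 3β-alcohol.

Step 16
Reactants: 23 3β-alcohol; 24 angelic acid
Product: 25 methyl 8β-acetoxy-3α-angeloyloxyeudesma-4,11(13)-dien-12-oate
Conditions: PPh3, DIAD, PhMe, 0 °C → rt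
Reagents that add atoms: none
Why: Mitsunobu reaction, in which SN2 displacement of the oxyphosphonium group by angelate inverts C3 to 3α, attack at the fully substituted C5 being disfavoured, and the Z alkene is not isomerised to tiglate because the acid is never activated at its carbonyl group.

Step 17
Reactants: 25 3α-angelate
Product: 26 methyl 8β-acetoxy-3α-angeloyloxy-5α-hydroperoxyeudesma-4(15),11(13)-dien-12-oate (CNP0116769.2)
Conditions: O2, tetraphenylporphyrin (cat.), visible light, CH2Cl2, −20 °C; no reductive work-up
Reagents that add atoms: dioxygen, O=O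
Why: Schenck ene reaction, in which singlet oxygen attacks only the electron-rich tetrasubstituted C4=C5 alkene (acrylate and angelate are electron-poor) from the α face opposite C14, H-3 is β and so out of reach, and abstraction from the C15 methyl geminal to the acyloxy-bearing carbon should be preferred over H-6α, so that O bonds to C5 (5α) and the alkene moves to C4=C15.

**Compound list**
1 | 3-methylcyclopent-2-en-1-one | CC1=CC(=O)CC1 | starting material
2 | 2-(trimethylsilyloxy)buta-1,3-diene | C=CC(=C)O[Si](C)(C)C | starting material
3 | rac-cis-10-methyl-8-(trimethylsilyloxy)hydrind-7-en-3-one (H-5, C14 β) | C1=C(O[Si](C)(C)C)C[C@@]2(C)CCC(=O)[C@H]2C1 | intermediate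
4 | rac-3-(tert-butyldimethylsilyloxy)-10β-methyl-8-(trimethylsilyloxy)hydrinda-3(5),7-diene | C1=C(O[Si](C)(C)C)C[C@@]2(C)CCC(O[Si](C)(C)C(C)(C)C)=C2C1 | intermediate
5 | allyl bromide | C=CCBr | starting material
6 | rac-lithium Δ7-enolate of the C8 ketone (C3=C5 t-BuMe2Si enol ether kept) | C1=C(O[Li])C[C@@]2(C)CCC(O[Si](C)(C)C(C)(C)C)=C2C1 | intermediate (not isolated)
7 | rac-7β-allyl-3-(tert-butyldimethylsilyloxy)-10β-methylhydrind-3(5)-en-8-one | C=CC[C@H]1CC2=C(O[Si](C)(C)C(C)(C)C)CC[C@]2(C)CC1=O | intermediate
8 | (7S,10R)-7β-allyl-3-(tert-butyldimethylsilyloxy)-10β-methylhydrind-3(5)-en-8-one, single enantiomer | C=CC[C@H]1CC2=C(O[Si](C)(C)C(C)(C)C)CC[C@]2(C)CC1=O | intermediate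
9 | 7β-allyl-3-(tert-butyldimethylsilyloxy)-10β-methylhydrind-3(5)-en-8β-ol | C=CC[C@H]1CC2=C(O[Si](C)(C)C(C)(C)C)CC[C@]2(C)C[C@H]1O | intermediate
10 | 8β-acetoxy-7β-allyl-3-(tert-butyldimethylsilyloxy)-10β-methylhydrind-3(5)-ene | C=CC[C@H]1CC2=C(O[Si](C)(C)C(C)(C)C)CC[C@]2(C)C[C@H]1OC(C)=O | intermediate
11 | 8β-acetoxy-7β-allyl-10β-methyl-5βH-hydrindan-3-one | C=CC[C@H]1C[C@@H]2C(=O)CC[C@]2(C)C[C@H]1OC(C)=O | intermediate
12 | 1,2,4-trioxolane (ozonide) of the allyl group of 11 | O1COOC1C[C@H]2C[C@@H]3C(=O)CC[C@]3(C)C[C@H]2OC(C)=O | intermediate (not isolated)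
13 | (8β-acetoxy-10β-methyl-3-oxo-5βH-hydrindan-7β-yl)acetaldehyde | O=CC[C@H]1C[C@@H]2C(=O)CC[C@]2(C)C[C@H]1OC(C)=O | intermediate
14 | Mannich base, 13-(dimethylamino) aldehyde (C11 epimers) | CN(C)CC(C=O)[C@H]1C[C@@H]2C(=O)CC[C@]2(C)C[C@H]1OC(C)=O | intermediate (not isolated)
15 | 8β-acetoxy-3-oxo-4,15-dinor-5βH-eudesm-11(13)-en-12-al | C=C(C=O)[C@H]1C[C@@H]2C(=O)CC[C@]2(C)C[C@H]1OC(C)=O | intermediate
16 | 8β-acetoxy-3-oxo-4,15-dinor-5βH-eudesm-11(13)-en-12-oic acid | C=C(C(=O)O)[C@H]1C[C@@H]2C(=O)CC[C@]2(C)C[C@H]1OC(C)=O | intermediate
17 | methyl 8β-acetoxy-3-oxo-4,15-dinor-5βH-eudesm-11(13)-en-12-oate | C=C(C(=O)OC)[C@H]1C[C@@H]2C(=O)CC[C@]2(C)C[C@H]1OC(C)=O | intermediate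
18 | methyl 8β-acetoxy-3-(trimethylsilyloxy)-4,15-dinoreudesma-3(5),11(13)-dien-12-oate | C=C(C(=O)OC)[C@H]1CC2=C(O[Si](C)(C)C)CC[C@]2(C)C[C@H]1OC(C)=O | intermediate
19 | acetamidine hydrochloride | CC(N)=N.Cl | starting material
20 | 3-chloro-3-methyl-3H-diazirine | CC1(Cl)N=N1 | intermediate
21 | α-face chloro(methyl)cyclopropane on C3–C5 of 18, chloride over the five-membered ring | C=C(C(=O)OC)[C@H]1C[C@@]23[C@](C)(Cl)[C@]2(O[Si](C)(C)C)CC[C@]3(C)C[C@H]1OC(C)=O | intermediate (not isolated)
22 | methyl 8β-acetoxy-3-oxoeudesma-4,11(13)-dien-12-oate | C=C(C(=O)OC)[C@H]1CC2=C(C)C(=O)CC[C@]2(C)C[C@H]1OC(C)=O | intermediate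
23 | methyl 8β-acetoxy-3β-hydroxyeudesma-4,11(13)-dien-12-oate | C=C(C(=O)OC)[C@H]1CC2=C(C)[C@@H](O)CC[C@]2(C)C[C@H]1OC(C)=O | intermediate
24 | angelic acid, (Z)-2-methylbut-2-enoic acid | C/C=C(/C)C(=O)O | starting material
25 | methyl 8β-acetoxy-3α-angeloyloxyeudesma-4,11(13)-dien-12-oate | C=C(C(=O)OC)[C@H]1CC2=C(C)[C@H](OC(=O)/C(C)=C\C)CC[C@]2(C)C[C@H]1OC(C)=O | intermediate
26 | methyl 8β-acetoxy-3α-angeloyloxy-5α-hydroperoxyeudesma-4(15),11(13)-dien-12-oate (CNP0116769.2) | C=C(C(=O)OC)[C@H]1C[C@@]2(OO)C(=C)[C@H](OC(=O)/C(C)=C\C)CC[C@]2(C)C[C@H]1OC(C)=O | target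

Total step count: 17. Longest linear sequence: 16 (steps 1–12 and 14–17; step 13 is a one-step branch).

**Steps most likely to fail**

1) Step 14 (key step).
- Risk: the carbene may rearrange to vinyl chloride or be consumed by diazirine before it reaches the hindered tetrasubstituted double bond. Traces of HCl may strip the silyl group. Addition with the chloride turned towards OSiMe3 and C6 gives an adduct that cannot open.
- Fallback: it uses known chemistry, sets out from 18 and returns at 22.
- A Furukawa-type Simmons–Smith ethylidene transfer (Et2Zn, MeCHI2, CH2Cl2, 0 °C) is selective for electron-rich alkenes and tolerates esters. It gives the methyl-substituted siloxycyclopropane F1.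
- Ito–Saegusa oxidative opening with FeCl3 in DMF cleaves the C3–C5 bond through the tertiary C5 radical and gives the ring-expanded β-chloro ketone F2.
- NaOAc in refluxing MeOH removes HCl to give 22.
- Both C4 epimers of F1 are productive, because this opening makes no stereoelectronic demand on C4.

2) Step 2.
- Risk: deprotonation may occur at the less hindered C2 rather than at C5, or silyl groups may be exchanged or lost, which would erase the difference between the two carbonyl positions.
- Fallback: it sets out from 1 and returns at 4.
- Bromination and dehydrobromination (Br2, then Et3N, CH2Cl2, 0 °C) give 2-bromo-3-methylcyclopent-2-en-1-one F3, a more reactive dienophile.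
- Its Diels–Alder reaction with 2 under the conditions of step 1 gives the 5β-bromo adduct F4.
- Reductive silylation of this α-bromo ketone (Zn, t-BuMe2SiCl, TMEDA, THF) generates the enolate only between C3 and C5 and so gives 4 regiospecifically.

3) Step 16.
- Risk: the allylic oxyphosphonium salt may ionise, leading to elimination to the 2,4-diene or to capture without clean inversion.
- Fallback: it sets out from 22 and returns at 25.
- Corey–Bakshi–Shibata reduction with (S)-2-methyl-CBS-oxazaborolidine and catecholborane (PhMe, −78 °C) treats the methyl-bearing alkene side as the large group. It should override the substrate bias and give the 3α-alcohol F5 directly.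
- F5 is then acylated with retention by the Yamaguchi-type mixed anhydride of angelic acid F6. F6 is made from 24, 2,4,6-trichlorobenzoyl chloride and Et3N in PhMe and is used without DMAP at 80 °C, so that the Z geometry is kept.

**Further compounds**
F1 | step 14 | ethylidene adduct of 18, 4-methyl-3-(trimethylsilyloxy)cyclopropane on C3–C5 (α face, C4 epimers) | C=C(C(=O)OC)[C@H]1C[C@@]23C(C)[C@]2(O[Si](C)(C)C)CC[C@]3(C)C[C@H]1OC(C)=O
F2 | step 14 | methyl 8β-acetoxy-5-chloro-3-oxoeudesm-11(13)-en-12-oate (C4 and C5 epimers) | C=C(C(=O)OC)[C@H]1CC2(Cl)C(C)C(=O)CC[C@]2(C)C[C@H]1OC(C)=O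
F3 | step 2 | 2-bromo-3-methylcyclopent-2-en-1-one | CC1=C(Br)C(=O)CC1
F4 | step 2 | rac-5β-bromo-10β-methyl-8-(trimethylsilyloxy)hydrind-7-en-3-one | C1=C(O[Si](C)(C)C)C[C@@]2(C)CCC(=O)[C@@]2(Br)C1
F5 | step 16 | methyl 8β-acetoxy-3α-hydroxyeudesma-4,11(13)-dien-12-oate | C=C(C(=O)OC)[C@H]1CC2=C(C)[C@H](O)CC[C@]2(C)C[C@H]1OC(C)=O
F6 | step 16 | angelic 2,4,6-trichlorobenzoic anhydride | C/C=C(/C)C(=O)OC(=O)c1c(Cl)cc(Cl)cc1Cl
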